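**Strategy.** The hydroperoxy-dienone ring C is a phenol in disguise: singlet oxygen adds para to OH at the very end (naphthalene locants throughout). What must be built is a tetralin with the C1 quaternary centre next to the C2 isopropenyl methine. Ring B (C1–C2–C3–C4–C4a–C8a) is closed by forming C2–C3: the aryl vinyl group of a styrene is hydroborated and copper delivers the primary alkyl group intramolecularly, anti-SN2', to a 2-methylallyl chloride on C1. The step exploits that C2 is the γ-terminus of the isopropenyl allyl unit, so one operation gives ring B, the C2 stereocentre and the isopropenyl group. C1 comes from an asymmetric conjugate addition to 3-methylcyclopentenone, whose ring is then cleaved.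

Key step: step 8

Assumption: which ligand hand gives the R centre in step 2 and which hand is matched in step 8 cannot be predicted with certainty; the hands are to be fixed by one trial each.

**Step 1**
Reactants: 1 1-chloro-3-methoxy-2-methylbenzene
Product: 3 5-bromo-1-chloro-3-methoxy-2-methylbenzene, via aryl pinacolboronate 2 (not isolated)
Conditions: [Ir(OMe)(cod)]2 (1.5 mol %), 4,4'-di-tert-butyl-2,2'-bipyridine, B2pin2, THF, 80 °C; then CuBr2, MeOH/H2O, 80 °C
Reagents that add atoms: copper dibromide, [Cu+2].[Br-].[Br-]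
Why: Iridium-catalysed C–H borylation is sterically controlled and should take the only ring C–H without an ortho substituent (meta to both Cl and OMe), and the boronate is then converted to the bromide by copper-mediated bromodeboronation in the same flask.

**Step 2**
Reactants: 3 5-bromo-1-chloro-3-methoxy-2-methylbenzene; 4 3-methylcyclopent-2-en-1-one
Product: 8 (R)-3-(3-chloro-5-methoxy-4-methylphenyl)-3-methylcyclopent-1-en-1-yl acetate, via aryllithium 5 (not isolated), via aryldimethylalane 6 (not isolated), via aluminium enolate 7 (not isolated)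
Conditions: n-BuLi, THF, −78 °C; Me2AlCl, −78 °C to rt; then 4, Cu(OTf)2 (5 mol %), chiral sulfonate-bearing imidazolinium salt (NHC ligand precursor, 6 mol %), THF, −30 °C; then Ac2O, −30 °C to rt
Reagents that add atoms: acetic anhydride, CC(=O)OC(C)=O
Why: Copper-catalysed asymmetric conjugate addition of an aryl(dimethyl)alane to a β-substituted cyclic enone sets the benzylic quaternary centre under ligand control (ligand hand chosen for R), and O-acetylation of the aluminium enolate fixes the enol double bond on the side of the quaternary carbon.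

**Step 3**
Reactants: 8 (R)-3-(3-chloro-5-methoxy-4-methylphenyl)-3-methylcyclopent-1-en-1-yl acetate
Product: 11 methyl (4S)-4-(3-chloro-5-methoxy-4-methylphenyl)-4-methyl-5-oxopentanoate, via mixed anhydride 9 (not isolated), via aldehyde acid 10 (not isolated)
Conditions: O3, CH2Cl2, −78 °C; Me2S, −78 °C to rt; aq. NaHCO3, then acidify; then TMSCHN2, PhMe/MeOH, 0 °C
Reagents that add atoms: ozone, [O-][O+]=O; (trimethylsilyl)diazomethane, C[Si](C)(C)C=[N+]=[N-]
Why: Ozonolysis cleaves the enol acetate C=C bond of the five-membered ring much faster than it attacks the arene, giving the neopentyl aldehyde (future C2) and, after anhydride hydrolysis and methylation, the propanoate arm; the stereocentre is untouched and becomes S only because CHO outranks aryl.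

**Step 4**
Reactants: 11 methyl (4S)-4-(3-chloro-5-methoxy-4-methylphenyl)-4-methyl-5-oxopentanoate
Product: 12 methyl (4S)-4-(2-bromo-3-chloro-5-methoxy-4-methylphenyl)-4-methyl-5-oxopentanoate
Conditions: NBS, MeCN, 0 °C to rt
Reagents that add atoms: N-bromosuccinimide, O=C1CCC(=O)N1Br
Why: Electrophilic aromatic bromination should go para to the methoxy group (ortho to Cl), because the other free position is ortho to OMe, shielded by the O-methyl group and flanked by the quaternary carbon.

**Step 5**
Reactants: 12 methyl (4S)-4-(2-bromo-3-chloro-5-methoxy-4-methylphenyl)-4-methyl-5-oxopentanoate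
Product: 13 methyl (4S)-4-(3-chloro-2-ethenyl-5-methoxy-4-methylphenyl)-4-methyl-5-oxopentanoate
Conditions: tributyl(vinyl)stannane, Pd(PtBu3)2 (5 mol %), CsF, 1,4-dioxane, 60 °C
Reagents that add atoms: tributyl(vinyl)stannane, C=C[Sn](CCCC)(CCCC)CCCC
Why: Stille coupling occurs at the C–Br bond, which adds to zerovalent palladium far faster than the C–Cl bond at this temperature, and the neutral fluoride-promoted conditions spare the aldehyde and the ester.

**Step 6**
Reactants: 13 methyl (4S)-4-(3-chloro-2-ethenyl-5-methoxy-4-methylphenyl)-4-methyl-5-oxopentanoate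
Product: 14 methyl (4S)-4-(3-chloro-2-ethenyl-5-methoxy-4-methylphenyl)-5-hydroxy-4,6-dimethylhept-6-enoate (both C5 epimers)
Conditions: isopropenylmagnesium bromide (1.2 equiv), THF, −78 °C; sat. NH4Cl at −78 °C; crude product used at once
Reagents that add atoms: isopropenylmagnesium bromide, C=C(C)[Mg]Br
Why: Grignard 1,2-addition to the aldehyde is much faster than attack on the ester at −78 °C, the cold quench keeps the alkoxide from lactonising, and the new carbinol centre needs no control because step 7 erases it.

**Step 7**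
Reactants: 14 methyl (4S)-4-(3-chloro-2-ethenyl-5-methoxy-4-methylphenyl)-5-hydroxy-4,6-dimethylhept-6-enoate
Product: 15 methyl (4R,5E)-7-chloro-4-(3-chloro-2-ethenyl-5-methoxy-4-methylphenyl)-4,6-dimethylhept-5-enoate
Conditions: SOCl2, Et2O, 0 °C to rt
Reagents that add atoms: thionyl chloride, O=S(Cl)Cl
Why: The chlorosulfite of the secondary allylic alcohol collapses by SNi' allylic transposition to the primary (E)-allylic chloride, since direct substitution at the neopentyl carbinol carbon is blocked; the quaternary centre is untouched (descriptor R by priority change only).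

**Step 8**
Reactants: 15 methyl (4R,5E)-7-chloro-4-(3-chloro-2-ethenyl-5-methoxy-4-methylphenyl)-4,6-dimethylhept-5-enoate
Product: 17 methyl 3-[(1R,2R)-5-chloro-7-methoxy-1,6-dimethyl-2-(prop-1-en-2-yl)-1,2,3,4-tetrahydronaphthalen-1-yl]propanoate, via B-alkyl-9-BBN 16 (not isolated)
Conditions: (9-BBN-H)2 (0.55 equiv), THF, 60 °C; then KOMe (1.2 equiv), CuOAc (10 mol %), the matched hand of DTBM-SEGPHOS (11 mol %), 1,4-dioxane, 0.01 M, 40 °C
Reagents that add atoms: none
Why: 9-BBN adds only to the monosubstituted aryl vinyl group (boron at the terminal carbon, future C3; the trisubstituted allylic alkene and the ester are inert), methoxide forms the borate that passes its primary alkyl group to copper, and the alkylcopper attacks the γ-carbon (C2) of the allylic chloride with anti loss of chloride, so the C2–C3 bond, the C2 stereocentre and the isopropenyl group arise together. The closest known reaction is the copper-catalysed γ-selective allyl–alkyl coupling of alkyl-9-BBN reagents with allylic chlorides and phosphates, used here in ring-closing form. Ring B closes in a 6-exo-trig mode, the alkene being exocyclic to the forming ring; α-attack would need an eight-membered ring and should not compete. C2 is controlled by the C1 quaternary centre in a chair-like transition state: the alkenyl residue is pseudo-equatorial to avoid 1,3-allylic strain with the arene, the small methyl takes the crowded inside position next to the alkene, and the propanoate arm lies anti to the incoming C–Cu bond, which places methyl and isopropenyl cis (1R,2R). The step needs face selectivity at C2 and γ-regioselectivity: the first rests on this methyl-versus-chain difference, which is small and is therefore reinforced by the bulky bisphosphine on copper, and the second rests on ring size and the SN2' preference of alkylcopper. High dilution suppresses intermolecular coupling, and KOMe is degenerate toward the methyl ester.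

**Step 9**
Reactants: 17 methyl 3-[(1R,2R)-5-chloro-7-methoxy-1,6-dimethyl-2-(prop-1-en-2-yl)-1,2,3,4-tetrahydronaphthalen-1-yl]propanoate
Product: 18 methyl 3-[(1R,2R)-5-ethenyl-7-methoxy-1,6-dimethyl-2-(prop-1-en-2-yl)-1,2,3,4-tetrahydronaphthalen-1-yl]propanoate
Conditions: tributyl(vinyl)stannane, Pd(PtBu3)2 (5 mol %), CsF, 1,4-dioxane, 100 °C
Reagents that add atoms: tributyl(vinyl)stannane, C=C[Sn](CCCC)(CCCC)CCCC
Why: Fluoride-promoted Stille coupling with the electron-rich, bulky phosphine catalyst engages the hindered aryl chloride at the higher temperature, while the isopropenyl group and the ester are inert.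

**Step 10**
Reactants: 18 methyl 3-[(1R,2R)-5-ethenyl-7-methoxy-1,6-dimethyl-2-(prop-1-en-2-yl)-1,2,3,4-tetrahydronaphthalen-1-yl]propanoate
Product: 20 methyl 3-[(1R,2R)-5-ethenyl-7-hydroxy-1,6-dimethyl-2-(prop-1-en-2-yl)-1,2,3,4-tetrahydronaphthalen-1-yl]propanoate, via hydroxy acid 19 (not isolated)
Conditions: NaSEt (6 equiv), DMF, 110 °C; 1 M HCl work-up; then TMSCHN2 (1.1 equiv), PhMe/MeOH, 0 °C
Reagents that add atoms: (trimethylsilyl)diazomethane, C[Si](C)(C)C=[N+]=[N-]
Why: Thiolate SN2 demethylation frees the phenol without acid, so both alkenes survive; it also cleaves the methyl ester, which is restored by TMSCHN2 because the carboxylic acid is methylated far faster than the phenol.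

**Step 11**
Reactants: 20 methyl 3-[(1R,2R)-5-ethenyl-7-hydroxy-1,6-dimethyl-2-(prop-1-en-2-yl)-1,2,3,4-tetrahydronaphthalen-1-yl]propanoate
Product: 21 trigonochinene C, methyl 3-[(1R,2R,4aR)-5-ethenyl-4a-hydroperoxy-1,6-dimethyl-7-oxo-2-(prop-1-en-2-yl)-1,2,3,4,4a,7-hexahydronaphthalen-1-yl]propanoate
Conditions: O2, 5,10,15,20-tetraphenylporphyrin (1 mol %), visible light, CH2Cl2/MeOH, −20 °C; non-reductive work-up
Reagents that add atoms: dioxygen, O=O
Why: Singlet oxygen attacks the electron-rich phenol at the para carbon C4a (phenol para-hydroperoxidation, much faster than ene reaction at the 1,1-disubstituted alkene or cycloaddition at the twisted styrene) and should enter syn to the axial C1 methyl, the only face from which ring B passes directly into a chair with axial OOH and equatorial isopropenyl, which gives 4aR.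

**Compound list**
1 | 1-chloro-3-methoxy-2-methylbenzene (3-chloro-2-methylanisole) | COc1cccc(Cl)c1C | starting material
2 | 2-(3-chloro-5-methoxy-4-methylphenyl)-4,4,5,5-tetramethyl-1,3,2-dioxaborolane | COc1cc(B2OC(C)(C)C(C)(C)O2)cc(Cl)c1C | intermediate
3 | 5-bromo-1-chloro-3-methoxy-2-methylbenzene | COc1cc(Br)cc(Cl)c1C | intermediate
4 | 3-methylcyclopent-2-en-1-one | CC1=CC(=O)CC1 | starting material
5 | (3-chloro-5-methoxy-4-methylphenyl)lithium | COc1cc([Li])cc(Cl)c1C | intermediate
6 | (3-chloro-5-methoxy-4-methylphenyl)dimethylalane | COc1cc([Al](C)C)cc(Cl)c1C | intermediate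
7 | dimethylaluminium (R)-3-(3-chloro-5-methoxy-4-methylphenyl)-3-methylcyclopent-1-en-1-olate | C[Al](C)OC1=C[C@@](c2cc(OC)c(C)c(Cl)c2)(C)CC1 | intermediate
8 | (R)-3-(3-chloro-5-methoxy-4-methylphenyl)-3-methylcyclopent-1-en-1-yl acetate | CC(=O)OC1=C[C@@](c2cc(OC)c(C)c(Cl)c2)(C)CC1 | intermediate
9 | acetic (4S)-4-(3-chloro-5-methoxy-4-methylphenyl)-4-methyl-5-oxopentanoic anhydride | O=C[C@@](c1cc(OC)c(C)c(Cl)c1)(C)CCC(=O)OC(C)=O | intermediate
10 | (4S)-4-(3-chloro-5-methoxy-4-methylphenyl)-4-methyl-5-oxopentanoic acid | O=C[C@@](c1cc(OC)c(C)c(Cl)c1)(C)CCC(=O)O | intermediate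
11 | methyl (4S)-4-(3-chloro-5-methoxy-4-methylphenyl)-4-methyl-5-oxopentanoate | O=C[C@@](c1cc(OC)c(C)c(Cl)c1)(C)CCC(=O)OC | intermediate
12 | methyl (4S)-4-(2-bromo-3-chloro-5-methoxy-4-methylphenyl)-4-methyl-5-oxopentanoate | O=C[C@@](c1cc(OC)c(C)c(Cl)c1Br)(C)CCC(=O)OC | intermediate
13 | methyl (4S)-4-(3-chloro-2-ethenyl-5-methoxy-4-methylphenyl)-4-methyl-5-oxopentanoate | O=C[C@@](c1cc(OC)c(C)c(Cl)c1C=C)(C)CCC(=O)OC | intermediate
14 | methyl (4S)-4-(3-chloro-2-ethenyl-5-methoxy-4-methylphenyl)-5-hydroxy-4,6-dimethylhept-6-enoate (C5 epimers) | C=C(C)C(O)[C@@](c1cc(OC)c(C)c(Cl)c1C=C)(C)CCC(=O)OC | intermediate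
15 | methyl (4R,5E)-7-chloro-4-(3-chloro-2-ethenyl-5-methoxy-4-methylphenyl)-4,6-dimethylhept-5-enoate | ClC/C(C)=C/[C@@](c1cc(OC)c(C)c(Cl)c1C=C)(C)CCC(=O)OC | intermediate
16 | methyl (4R,5E)-4-{2-[2-(9-borabicyclo[3.3.1]nonan-9-yl)ethyl]-3-chloro-5-methoxy-4-methylphenyl}-7-chloro-4,6-dimethylhept-5-enoate | ClC/C(C)=C/[C@@](c1cc(OC)c(C)c(Cl)c1CCB2C3CCCC2CCC3)(C)CCC(=O)OC | intermediate
17 | methyl 3-[(1R,2R)-5-chloro-7-methoxy-1,6-dimethyl-2-(prop-1-en-2-yl)-1,2,3,4-tetrahydronaphthalen-1-yl]propanoate | Clc1c(C)c(OC)cc2c1CC[C@H](C(=C)C)[C@@]2(C)CCC(=O)OC | intermediate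
18 | methyl 3-[(1R,2R)-5-ethenyl-7-methoxy-1,6-dimethyl-2-(prop-1-en-2-yl)-1,2,3,4-tetrahydronaphthalen-1-yl]propanoate | C=Cc1c(C)c(OC)cc2c1CC[C@H](C(=C)C)[C@@]2(C)CCC(=O)OC | intermediate
19 | 3-[(1R,2R)-5-ethenyl-7-hydroxy-1,6-dimethyl-2-(prop-1-en-2-yl)-1,2,3,4-tetrahydronaphthalen-1-yl]propanoic acid | C=Cc1c(C)c(O)cc2c1CC[C@H](C(=C)C)[C@@]2(C)CCC(=O)O | intermediate
20 | methyl 3-[(1R,2R)-5-ethenyl-7-hydroxy-1,6-dimethyl-2-(prop-1-en-2-yl)-1,2,3,4-tetrahydronaphthalen-1-yl]propanoate | C=Cc1c(C)c(O)cc2c1CC[C@H](C(=C)C)[C@@]2(C)CCC(=O)OC | intermediate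
21 | trigonochinene C, methyl 3-[(1R,2R,4aR)-5-ethenyl-4a-hydroperoxy-1,6-dimethyl-7-oxo-2-(prop-1-en-2-yl)-1,2,3,4,4a,7-hexahydronaphthalen-1-yl]propanoate | C=CC1=C(C)C(=O)C=C2[C@]1(OO)CC[C@H](C(=C)C)[C@@]2(C)CCC(=O)OC | target

**Step count.** Total: 11 steps. Longest linear sequence: 11 steps (1 to 21).

**Steps most likely to fail**

Step 8. The alkyl group may pass to copper too slowly and protodeboronate, or the two faces of the allyl terminus C2 may not be told apart well enough, because methyl and the propanoate arm on C1 differ little in size. The fallback leaves the route at 13 and returns at 17, closing the same C2–C3 bond by a Lewis-acid carbonyl–ene cyclisation instead. Wittig olefination of 13 with isopropylidenetriphenylphosphorane should give methyl (4R)-4-(3-chloro-2-ethenyl-5-methoxy-4-methylphenyl)-4,6-dimethylhept-5-enoate F1. Hydroboration of its aryl vinyl group with 9-BBN and oxidation with NaBO3 should give methyl (4R)-4-[3-chloro-2-(2-hydroxyethyl)-5-methoxy-4-methylphenyl]-4,6-dimethylhept-5-enoate F2, and oxidation with DMP the arylacetaldehyde methyl (4R)-4-[3-chloro-5-methoxy-4-methyl-2-(2-oxoethyl)phenyl]-4,6-dimethylhept-5-enoate F3. Treatment with Me2AlCl in CH2Cl2 at −78 °C (isopulegol-type ene reaction through a compact chair) should give methyl 3-[(1R,2R,3R)-5-chloro-3-hydroxy-7-methoxy-1,6-dimethyl-2-(prop-1-en-2-yl)-1,2,3,4-tetrahydronaphthalen-1-yl]propanoate F4, with OH and isopropenyl trans and with alcohol diastereomers that can be separated. Barton–McCombie deoxygenation through the xanthate methyl 3-[(1R,2R,3R)-5-chloro-7-methoxy-1,6-dimethyl-3-{[(methylsulfanyl)carbonothioyl]oxy}-2-(prop-1-en-2-yl)-1,2,3,4-tetrahydronaphthalen-1-yl]propanoate F5 (NaH, CS2, MeI; then Bu3SnH, AIBN, 80 °C) should give 17.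

Step 2. Aryl transfer to the hindered β-carbon of the five-membered enone may be sluggish, enantioselectivity may erode, or O-acylation of the aluminium enolate may be incomplete. The fallback leaves the route at 3 and returns at 8 by exchanging the roles of the two groups. Lithiation of 3 and addition to 3-ethoxycyclopent-2-en-1-one with acidic work-up (Stork–Danheiser transposition) should give 3-(3-chloro-5-methoxy-4-methylphenyl)cyclopent-2-en-1-one F6. Copper-catalysed asymmetric conjugate addition of Me3Al (copper thiophene-2-carboxylate, Cu(O2CC4H3S), with a chiral phosphoramidite, Et2O, −30 °C) and trapping with Ac2O should then give 8.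

Step 11. Oxygen delivery at C4a may show poor facial selectivity, and singlet oxygen may also react in an ene reaction at the isopropenyl group or add to the styrene. The fallback leaves the route at 20 and returns at 21: base-mediated autoxidation of the phenolate with triplet oxygen (KOtBu, O2, t-BuOH/THF, −20 °C), a phenoxide electron-transfer and radical-recombination pathway that ignores isolated alkenes. It makes no new compound.

**Further compounds**
F1 | step 8 | methyl (4R)-4-(3-chloro-2-ethenyl-5-methoxy-4-methylphenyl)-4,6-dimethylhept-5-enoate | CC(C)=C[C@@](c1cc(OC)c(C)c(Cl)c1C=C)(C)CCC(=O)OC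
F2 | step 8 | methyl (4R)-4-[3-chloro-2-(2-hydroxyethyl)-5-methoxy-4-methylphenyl]-4,6-dimethylhept-5-enoate | CC(C)=C[C@@](c1cc(OC)c(C)c(Cl)c1CCO)(C)CCC(=O)OC
F3 | step 8 | methyl (4R)-4-[3-chloro-5-methoxy-4-methyl-2-(2-oxoethyl)phenyl]-4,6-dimethylhept-5-enoate | CC(C)=C[C@@](c1cc(OC)c(C)c(Cl)c1CC=O)(C)CCC(=O)OC
F4 | step 8 | methyl 3-[(1R,2R,3R)-5-chloro-3-hydroxy-7-methoxy-1,6-dimethyl-2-(prop-1-en-2-yl)-1,2,3,4-tetrahydronaphthalen-1-yl]propanoate | Clc1c(C)c(OC)cc2c1C[C@@H](O)[C@H](C(=C)C)[C@@]2(C)CCC(=O)OC
F5 | step 8 | methyl 3-[(1R,2R,3R)-5-chloro-7-methoxy-1,6-dimethyl-3-{[(methylsulfanyl)carbonothioyl]oxy}-2-(prop-1-en-2-yl)-1,2,3,4-tetrahydronaphthalen-1-yl]propanoate | Clc1c(C)c(OC)cc2c1C[C@@H](OC(=S)SC)[C@H](C(=C)C)[C@@]2(C)CCC(=O)OC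
F6 | step 2 | 3-(3-chloro-5-methoxy-4-methylphenyl)cyclopent-2-en-1-one | O=C1C=C(c2cc(OC)c(C)c(Cl)c2)CC1
F0 | step 11 | none | none
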